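Counted in fractions of its own charge, each substrate starts at one, so I read the two earlier runs and the new flask on a single scale.

common to all: precatalyst 0.17 mM
- theta: left-handed substrate 0.0067 M; right-handed substrate 0.0067 M; coupling partner 0.030 M; run made earlier
- epsilon: left-handed substrate 0.015 M; right-handed substrate 0.015 M; coupling partner 0.030 M; run made earlier
- flask: left-handed substrate 0.010 M; right-handed substrate 0.010 M; coupling partner 0.0300 M; time 40 h

| run | time / h | right-handed substrate / % | left-handed substrate / % |
|---|---|---|---|
| theta | 3.00 | 48.1 | 36.5 |
| theta | 6.00 | 45.5 | 18.9 |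
| theta | 10.0 | 40.1 | 5.1 |
| theta | 15.0 | 32.8 | 0.9 |
| theta | 20.0 | 27.3 | 0.4 |
| theta | 25.0 | 22.5 | 0 |
| epsilon | 2.00 | 49.1 | 45.8 |
| epsilon | 3.00 | 49.3 | 42.4 |
| epsilon | 4.00 | 48.5 | 36.9 |
| epsilon | 6.00 | 47.1 | 27.5 |
| epsilon | 10.0 | 43.3 | 13.5 |
| epsilon | 15.0 | 39.9 | 5.3 |
| epsilon | 25.0 | 32.9 | 0.7 |

(scatter of a reading: 0.3 percentage points)

- whether the excess of right-handed substrate over left-handed substrate among what is left of the two reaches 98% by 40 h (yes / no)
- the highest excess of right-handed substrate over left-handed substrate among what is left of the two up to 40 h

Let l and r be the fractions left of left-handed and right-handed substrate. The selectivity factor s is ln l over ln r, and I read it at both ends of the range of charges: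

theta, 10.0 h: s = 10.3
epsilon, 15.0 h: s = 9.95

Since l/r equals r raised to s less 1, the wanted excess gives a critical remainder, the fraction of right-handed substrate left when the excess reaches 98%:

r = 0.598 to 0.612

The flask's charge of 0.010 M lies between the other two, so I took their crossing times as its bracket. Theta crossed between readings, and epsilon I carried past its last reading on its last slope, which makes that bound approximate:

from below: 17.0 h
from above: 29.3 h

That upper bound stands 10.7 h short of the limit, so I answered yes. My bracket gave no top.

The forecast said yes and >99.9%, with about 22 h inside my bracket, and argued “Partner stays in excess, so the excess keeps climbing”.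

The flask gave yes and >99.9%.

    coupling partner + precatalyst → free catalyst + spent reagent (k = 0.00150 /M/s)
    2 free catalyst ⇌ resting dimer, settled at all times (K = 2280 /M)
    free catalyst + right-handed substrate ⇌ catalyst intermediate B (K = 35.0 /M, k = 21.8 /M/s)
    free catalyst + left-handed substrate ⇌ catalyst intermediate A (K = 163 /M, k = 5.24 /M/s)
    coupling partner + catalyst intermediate B → free catalyst + right-handed product (k = 0.183 /M/s)
    coupling partner ⇌ dormant form (K = 0.132, k = 1.78 × 10⁻⁵ /s)
    coupling partner + catalyst intermediate A → free catalyst + left-handed product (k = 0.531 /M/s)

The flask reached the level at 20.6 h, 19.4 h before the limit, with right-handed substrate at 0.615 of its own charge, close to the critical remainder of 0.612. By 40.0 h that fraction had fallen to 35%.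

The data are simulated on assumed constants; noise was put on by code.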